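**Strategy**

Everything rests on cutting the oxolane of the olivil half (O1, C2H2, carbinol C3, C4, benzylic C5) at O1–C2 and C3–C4. This exploits that C3 is an oxygen-bearing quaternary carbon beside the ring CH2: C2=C3 becomes an enol ether (a 2-benzyloxyallyl arene), while O1–C5–C4 becomes an allylic alcohol whose alkene ends in a boronate, the masked CH2OH. One photoredox polar radical crossover cycloaddition joins them: the carbinol oxygen adds to the CH2 of the enol-ether radical cation and the tertiary α-alkoxy radical at C3 closes 5-exo onto C4, C5 setting both new centres. The regioisomeric enol ether gives the second half, which acid converts into the tetralin; Suzuki coupling and hydrogenolysis finish.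

Key step: step 8

Remark: half A is the oxolane (olivil-type) half and half B the tetralin (cycloolivil-type) half; the target is taken as (3S,4R,5S) in the oxolane and (1S,2S,3S) in the tetralin, as its SMILES reads; in step 2 the ProPhenol antipode is assumed to be the one that delivers the (S)-carbinol.

**Route**

Step 1
Reactants: 1 5-bromovanillin
Product: 2 4-(benzyloxy)-3-bromo-5-methoxybenzaldehyde
Conditions: BnBr, K2CO3, DMF, 60 °C
Reagents that add atoms: benzyl bromide, BrCc1ccccc1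
Why: Williamson etherification of the acidic phenol; benzyl is chosen because all six benzyl groups of the route fall together in the last step.

Step 2
Reactants: 2 4-(benzyloxy)-3-bromo-5-methoxybenzaldehyde
Product: 4 (S)-1-[4-(benzyloxy)-3-bromo-5-methoxyphenyl]prop-2-yn-1-ol, via trimethylsilyl alkyne 3 (not isolated)
Conditions: trimethylsilylacetylene, Me2Zn, ProPhenol ligand (20 mol %), Ph3PO, toluene, 0 °C, aq NH4Cl work-up; then K2CO3 (cat.), MeOH, rt
Reagents that add atoms: trimethylsilylacetylene, C#C[Si](C)(C)C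
Why: Zinc–ProPhenol-catalysed enantioselective alkynylation of an aryl aldehyde sets the carbinol centre by catalyst control, and methanolysis of the C–Si bond in the same flask frees the terminal alkyne.

Step 3
Reactants: 4 (S)-1-[4-(benzyloxy)-3-bromo-5-methoxyphenyl]prop-2-yn-1-ol
Product: 5 (S,E)-1-[4-(benzyloxy)-3-bromo-5-methoxyphenyl]-3-(4,4,5,5-tetramethyl-1,3,2-dioxaborolan-2-yl)prop-2-en-1-ol
Conditions: B2pin2, CuCl (5 mol %), Xantphos, NaOt-Bu (cat.), MeOH, THF, rt
Reagents that add atoms: bis(pinacolato)diboron, CC1(C)OB(OC1(C)C)B1OC(C)(C)C(C)(C)O1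
Why: Copper-catalysed formal hydroboration (syn borylcupration of the terminal alkyne, then protonation by methanol) should place boron on the terminal carbon and give the (E)-alkenylboronate without touching the aryl bromide or the carbinol centre.

Step 4
Reactants: 6 homoisovanillic acid, (3-hydroxy-4-methoxyphenyl)acetic acid
Product: 7 benzyl [3-(benzyloxy)-4-methoxyphenyl]acetate
Conditions: BnBr (2.2 equiv), K2CO3, DMF, 60 °C
Reagents that add atoms: benzyl bromide, BrCc1ccccc1
Why: Carboxylate and phenolate are both O-benzylated (Williamson-type alkylation), and the ester oxygen so installed is the one that ends as the tertiary benzyloxy group at C3.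

Step 5
Reactants: 7 benzyl [3-(benzyloxy)-4-methoxyphenyl]acetate
Product: 8 2-(benzyloxy)-4-[2-(benzyloxy)prop-2-en-1-yl]-1-methoxybenzene
Conditions: Cp2TiMe2 (2.5 equiv), toluene, 65 °C, dark; filtration through basic alumina
Reagents that add atoms: dimethyltitanocene Cp2TiMe2, [CH3-].[CH3-].[Ti+4].[cH-]1cccc1.[cH-]1cccc1
Why: Petasis methylenation of the ester carbonyl gives the 2-alkoxy-1-alkene regiospecifically, which enolisation of the corresponding benzyl ketone could not do.

Step 6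
Reactants: 9 homovanillic acid, (4-hydroxy-3-methoxyphenyl)acetic acid
Product: 10 benzyl [4-(benzyloxy)-3-methoxyphenyl]acetate
Conditions: BnBr (2.2 equiv), K2CO3, DMF, 60 °C
Reagents that add atoms: benzyl bromide, BrCc1ccccc1
Why: Same double O-benzylation (Williamson-type) as in step 4 on the regioisomeric acid.

Step 7
Reactants: 10 benzyl [4-(benzyloxy)-3-methoxyphenyl]acetate
Product: 11 1-(benzyloxy)-4-[2-(benzyloxy)prop-2-en-1-yl]-2-methoxybenzene
Conditions: Cp2TiMe2 (2.5 equiv), toluene, 65 °C, dark; filtration through basic alumina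
Reagents that add atoms: dimethyltitanocene Cp2TiMe2, [CH3-].[CH3-].[Ti+4].[cH-]1cccc1.[cH-]1cccc1
Why: Petasis methylenation as in step 5 gives the terminal enol ether of half B.

Step 8
Reactants: 5 (S,E)-1-[4-(benzyloxy)-3-bromo-5-methoxyphenyl]-3-(4,4,5,5-tetramethyl-1,3,2-dioxaborolan-2-yl)prop-2-en-1-ol; 8 2-(benzyloxy)-4-[2-(benzyloxy)prop-2-en-1-yl]-1-methoxybenzene
Product: 13 [(2S,3R,4S)-4-(benzyloxy)-4-[[3-(benzyloxy)-4-methoxyphenyl]methyl]-2-[4-(benzyloxy)-3-bromo-5-methoxyphenyl]oxolan-3-yl]methanol, via alkylboronate 12 (not isolated)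
Conditions: 5 (1 equiv), 8 (2 equiv), 9-mesityl-10-methylacridinium tetrafluoroborate (5 mol %), 2-phenylmalononitrile (20 mol %), 2,6-lutidine (10 mol %), degassed CH2Cl2, 450 nm LEDs, rt; then NaBO3·4H2O, THF/H2O, rt
Reagents that add atoms: sodium perborate tetrahydrate, O.O.O.O.[Na+].[O-]OB=O
Why: Proposed new method: the excited acridinium oxidises the 2-benzyloxyallyl unit of 8; the carbinol oxygen of 5 adds to the CH2 terminus of this radical cation (the C–O bond), and after proton loss the tertiary α-benzyloxy radical adds to the alkene carbon next to the carbinol centre (the C–C bond), the α-boryl radical being quenched by hydrogen-atom transfer from 2-phenylmalononitrile before perborate turns C–B into C–OH with retention. The closest known reaction type is the acridinium-catalysed polar radical crossover cycloaddition of alkenes with allylic alcohols to tetrahydrofurans, together with the trapping of enol-ether radical cations at their CH2 carbon by alcohols in anodic olefin coupling; an enol ether paired with an alkenylboronate has not been shown. The oxolane ring is closed by 5-exo-trig radical cyclisation. The stereocentre of 5 controls both new centres through the chair-like transition state of 5-hexenyl-type radical closure: the aryl group sits pseudo-equatorial and ends trans to CH2B, while at the radical carbon the benzyloxy group points away from the alkene and the arylmethyl group ends cis to CH2B, which is the olivil arrangement. The step needs O-attack at the enol ether to outcompete unproductive hole residence on the benzyloxy-methoxy arenes and benzylic deprotonation, and needs ring closure to outrun oxidation of the α-alkoxy radical: hole exchange is reversible and only the enol-ether channel leads on irreversibly, the alkenylboronate is a polarity-matched acceptor for the nucleophilic radical, lutidine suppresses acid-catalysed ketal formation, and 8 is used in excess.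

Step 9
Reactants: 5 (S,E)-1-[4-(benzyloxy)-3-bromo-5-methoxyphenyl]-3-(4,4,5,5-tetramethyl-1,3,2-dioxaborolan-2-yl)prop-2-en-1-ol; 11 1-(benzyloxy)-4-[2-(benzyloxy)prop-2-en-1-yl]-2-methoxybenzene
Product: 15 [(2S,3R,4S)-4-(benzyloxy)-4-[[4-(benzyloxy)-3-methoxyphenyl]methyl]-2-[4-(benzyloxy)-3-bromo-5-methoxyphenyl]oxolan-3-yl]methanol, via alkylboronate 14 (not isolated)
Conditions: 5 (1 equiv), 11 (2 equiv), 9-mesityl-10-methylacridinium tetrafluoroborate (5 mol %), 2-phenylmalononitrile (20 mol %), 2,6-lutidine (10 mol %), degassed CH2Cl2, 450 nm LEDs, rt; then NaBO3·4H2O, THF/H2O, rt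
Reagents that add atoms: sodium perborate tetrahydrate, O.O.O.O.[Na+].[O-]OB=O
Why: Proposed new method: the same acridinium-mediated polar radical crossover cycloaddition as in step 8 (alcohol attack on the CH2 of the enol-ether radical cation, 5-exo-trig closure of the α-benzyloxy radical onto the alkenylboronate under control of the carbinol centre, then C–B oxidation), whose closest known relative is the alkene/allylic alcohol cycloaddition to tetrahydrofurans.

Step 10
Reactants: 15 [(2S,3R,4S)-4-(benzyloxy)-4-[[4-(benzyloxy)-3-methoxyphenyl]methyl]-2-[4-(benzyloxy)-3-bromo-5-methoxyphenyl]oxolan-3-yl]methanol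
Product: 16 [(1S,2S,3S)-3,7-bis(benzyloxy)-1-[4-(benzyloxy)-3-bromo-5-methoxyphenyl]-3-(hydroxymethyl)-6-methoxy-1,2,3,4-tetrahydronaphthalen-2-yl]methanol
Conditions: BF3·OEt2 (1.2 equiv), CH2Cl2, −40 to 0 °C
Reagents that add atoms: none
Why: Lewis-acid ionisation of the benzylic C–O bond (cation stabilised by the para-benzyloxy group) and intramolecular Friedel–Crafts alkylation para to the methoxy group of the benzyl ring is the known olivil-to-cycloolivil rearrangement, in which the aryl group enters trans to the neighbouring CH2OH and the former ring CH2–O becomes the second CH2OH.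

Step 11
Reactants: 16 [(1S,2S,3S)-3,7-bis(benzyloxy)-1-[4-(benzyloxy)-3-bromo-5-methoxyphenyl]-3-(hydroxymethyl)-6-methoxy-1,2,3,4-tetrahydronaphthalen-2-yl]methanol; 13 [(2S,3R,4S)-4-(benzyloxy)-4-[[3-(benzyloxy)-4-methoxyphenyl]methyl]-2-[4-(benzyloxy)-3-bromo-5-methoxyphenyl]oxolan-3-yl]methanol
Product: 18 hexa-O-benzyl ether of 19, via arylboronate 17 (not isolated)
Conditions: 16, B2pin2 (1.05 equiv), Pd(dppf)Cl2 (5 mol %), KOAc, 1,4-dioxane, 90 °C; then 13, Pd(OAc)2 (5 mol %), SPhos (10 mol %), K3PO4, H2O, 90 °C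
Reagents that add atoms: none
Why: Miyaura borylation followed by Suzuki–Miyaura coupling in one flask joins the two aryl bromide carbons, SPhos coping with the two ortho-benzyloxy groups, while free hydroxyl groups are tolerated and no stereocentre is involved.

Step 12
Reactants: 18 hexa-O-benzyl ether of 19
Product: 19 CNP0252244.1
Conditions: H2 (1 atm), Pd(OH)2/C, EtOAc/MeOH, rt, monitored and stopped at full debenzylation
Reagents that add atoms: none
Why: Hydrogenolysis should cleave the four aryl and two tertiary alkyl benzyl ethers faster than the cyclic benzylic ether of the oxolane, releasing the target without touching any stereocentre.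

**Compound list**

1 | 5-bromovanillin (3-bromo-4-hydroxy-5-methoxybenzaldehyde) | COc1cc(C=O)cc(Br)c1O | starting material
2 | 4-(benzyloxy)-3-bromo-5-methoxybenzaldehyde | COc1cc(C=O)cc(Br)c1OCc1ccccc1 | intermediate
3 | (R)-1-[4-(benzyloxy)-3-bromo-5-methoxyphenyl]-3-(trimethylsilyl)prop-2-yn-1-ol | O[C@H](c1cc(OC)c(OCc2ccccc2)c(Br)c1)C#C[Si](C)(C)C | intermediate
4 | (S)-1-[4-(benzyloxy)-3-bromo-5-methoxyphenyl]prop-2-yn-1-ol | O[C@H](c1cc(OC)c(OCc2ccccc2)c(Br)c1)C#C | intermediate
5 | (S,E)-1-[4-(benzyloxy)-3-bromo-5-methoxyphenyl]-3-(4,4,5,5-tetramethyl-1,3,2-dioxaborolan-2-yl)prop-2-en-1-ol | O[C@H](c1cc(OC)c(OCc2ccccc2)c(Br)c1)/C=C/B1OC(C)(C)C(C)(C)O1 | intermediate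
6 | homoisovanillic acid, (3-hydroxy-4-methoxyphenyl)acetic acid | COc1ccc(CC(=O)O)cc1O | starting material
7 | benzyl [3-(benzyloxy)-4-methoxyphenyl]acetate | COc1ccc(CC(=O)OCc2ccccc2)cc1OCc1ccccc1 | intermediate
8 | 2-(benzyloxy)-4-[2-(benzyloxy)prop-2-en-1-yl]-1-methoxybenzene | COc1ccc(CC(=C)OCc2ccccc2)cc1OCc1ccccc1 | intermediate
9 | homovanillic acid, (4-hydroxy-3-methoxyphenyl)acetic acid | COc1cc(CC(=O)O)ccc1O | starting material
10 | benzyl [4-(benzyloxy)-3-methoxyphenyl]acetate | COc1cc(CC(=O)OCc2ccccc2)ccc1OCc1ccccc1 | intermediate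
11 | 1-(benzyloxy)-4-[2-(benzyloxy)prop-2-en-1-yl]-2-methoxybenzene | COc1cc(CC(=C)OCc2ccccc2)ccc1OCc1ccccc1 | intermediate
12 | (2S,3R,4S)-4-(benzyloxy)-4-[[3-(benzyloxy)-4-methoxyphenyl]methyl]-2-[4-(benzyloxy)-3-bromo-5-methoxyphenyl]-3-[(4,4,5,5-tetramethyl-1,3,2-dioxaborolan-2-yl)methyl]oxolane | COc1ccc(C[C@@]2(OCc3ccccc3)CO[C@H](c3cc(OC)c(OCc4ccccc4)c(Br)c3)[C@H]2CB2OC(C)(C)C(C)(C)O2)cc1OCc1ccccc1 | intermediate
13 | [(2S,3R,4S)-4-(benzyloxy)-4-[[3-(benzyloxy)-4-methoxyphenyl]methyl]-2-[4-(benzyloxy)-3-bromo-5-methoxyphenyl]oxolan-3-yl]methanol | COc1ccc(C[C@@]2(OCc3ccccc3)CO[C@H](c3cc(OC)c(OCc4ccccc4)c(Br)c3)[C@H]2CO)cc1OCc1ccccc1 | intermediate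
14 | (2S,3R,4S)-4-(benzyloxy)-4-[[4-(benzyloxy)-3-methoxyphenyl]methyl]-2-[4-(benzyloxy)-3-bromo-5-methoxyphenyl]-3-[(4,4,5,5-tetramethyl-1,3,2-dioxaborolan-2-yl)methyl]oxolane | COc1cc(C[C@@]2(OCc3ccccc3)CO[C@H](c3cc(OC)c(OCc4ccccc4)c(Br)c3)[C@H]2CB2OC(C)(C)C(C)(C)O2)ccc1OCc1ccccc1 | intermediate
15 | [(2S,3R,4S)-4-(benzyloxy)-4-[[4-(benzyloxy)-3-methoxyphenyl]methyl]-2-[4-(benzyloxy)-3-bromo-5-methoxyphenyl]oxolan-3-yl]methanol | COc1cc(C[C@@]2(OCc3ccccc3)CO[C@H](c3cc(OC)c(OCc4ccccc4)c(Br)c3)[C@H]2CO)ccc1OCc1ccccc1 | intermediate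
16 | [(1S,2S,3S)-3,7-bis(benzyloxy)-1-[4-(benzyloxy)-3-bromo-5-methoxyphenyl]-3-(hydroxymethyl)-6-methoxy-1,2,3,4-tetrahydronaphthalen-2-yl]methanol | COc1cc(cc(Br)c1OCc1ccccc1)[C@H]1c2cc(OCc3ccccc3)c(OC)cc2C[C@@](OCc2ccccc2)(CO)[C@@H]1CO | intermediate
17 | pinacol arylboronate of 16 (Bpin in place of Br) | COc1cc(cc(B2OC(C)(C)C(C)(C)O2)c1OCc1ccccc1)[C@H]1c2cc(OCc3ccccc3)c(OC)cc2C[C@@](OCc2ccccc2)(CO)[C@@H]1CO | intermediate
18 | hexa-O-benzyl ether of 19 (benzyl on the four phenolic and the two tertiary oxygens; biaryl bond between the former C–Br carbons of 13 and 16) | COc1ccc(C[C@@]2(OCc3ccccc3)CO[C@H](c3cc(OC)c(OCc4ccccc4)c(-c4cc([C@H]5c6cc(OCc7ccccc7)c(OC)cc6C[C@@](OCc6ccccc6)(CO)[C@@H]5CO)cc(OC)c4OCc4ccccc4)c3)[C@H]2CO)cc1OCc1ccccc1 | intermediate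
19 | CNP0252244.1, (3S,4R,5S)-5-[4-hydroxy-3-[2-hydroxy-5-[(1S,2S,3S)-3,7-dihydroxy-2,3-bis(hydroxymethyl)-6-methoxy-1,2,3,4-tetrahydronaphthalen-1-yl]-3-methoxyphenyl]-5-methoxyphenyl]-3-[(3-hydroxy-4-methoxyphenyl)methyl]-4-(hydroxymethyl)oxolan-3-ol | COc1ccc(C[C@@]2(O)CO[C@H](c3cc(OC)c(O)c(-c4cc([C@H]5c6cc(O)c(OC)cc6C[C@@](O)(CO)[C@@H]5CO)cc(OC)c4O)c3)[C@H]2CO)cc1O | target

**Step count and risks**

Total step count: 12. Longest linear sequence: 7 steps (1, 2, 3, 9, 10, 11, 12).

Steps most likely to fail: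

Step 8 (labelled). The hole may reside on the benzyl-protected dialkoxyarenes, the enol ether may lose its doubly activated benzylic proton and isomerise, the α-alkoxy radical may be oxidised before it cyclises, or facial selectivity at the radical carbon may be low. The fallback keeps the radical logic but uses known reactions; it sets out from 5 and 7 and comes back at 19. Ester 7 is homologated through its keto sulfoxonium ylide (Me3S(O)I, t-BuOK; then HBr) to 1-[3-(benzyloxy)-4-methoxyphenyl]-3-bromopropan-2-one F1. O-alkylation of 5 with F1 (Ag2O, CH2Cl2) gives keto ether F2. Ketyl–olefin cyclisation with SmI2/HMPA/t-BuOH in THF at −78 °C (5-exo, hydroxyl anti to the alkene-derived carbon, aryl trans) gives hydroxy alkylboronate F3, and NaBO3 oxidises it to the 4-hydroxy analogue of 13, diol F4. F4 takes the place of 13 in step 11 and gives penta-O-benzyl dimer F5, which the hydrogenolysis of step 12 converts into 19.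

Step 9 (labelled). The same processes may go wrong as in step 8. The fallback sets out from 5 and 10 and comes back at 19. Ester 10 gives 1-[4-(benzyloxy)-3-methoxyphenyl]-3-bromopropan-2-one F6 by the same homologation. Ag2O-mediated O-alkylation of 5 gives keto ether F7, SmI2/HMPA cyclisation gives hydroxy alkylboronate F8, and NaBO3 gives diol F9. BF3·OEt2 as in step 10 gives 3-hydroxy tetralin bromide F10. Borylation as in step 11 gives arylboronate F11, which couples with 13 to penta-O-benzyl dimer F12; hydrogenolysis as in step 12 gives 19.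

Step 12. Hydrogenolytic opening of the benzylic C–O bond of the oxolane may compete with the slow cleavage of the two tertiary benzyl ethers. The fallback sets out from 18 and comes back at 19 and makes no new compound. It replaces catalytic hydrogenolysis by electron-transfer debenzylation with lithium 4,4'-di-tert-butylbiphenylide in THF at −78 °C. The unsubstituted benzyl rings accept the electron more readily than the trioxygenated aryl rings, and the phenoxides formed first make those rings harder still to reduce, so the oxolane C–O bond should be spared; protonation gives 19.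

Further compounds
F1 | step 8 | 1-[3-(benzyloxy)-4-methoxyphenyl]-3-bromopropan-2-one | COc1ccc(CC(=O)CBr)cc1OCc1ccccc1
F2 | step 8 | 1-[3-(benzyloxy)-4-methoxyphenyl]-3-[[(1S,2E)-1-[4-(benzyloxy)-3-bromo-5-methoxyphenyl]-3-(4,4,5,5-tetramethyl-1,3,2-dioxaborolan-2-yl)prop-2-en-1-yl]oxy]propan-2-one | COc1ccc(CC(=O)CO[C@H](c2cc(OC)c(OCc3ccccc3)c(Br)c2)/C=C/B2OC(C)(C)C(C)(C)O2)cc1OCc1ccccc1
F3 | step 8 | (3S,4R,5S)-3-[[3-(benzyloxy)-4-methoxyphenyl]methyl]-5-[4-(benzyloxy)-3-bromo-5-methoxyphenyl]-4-[(4,4,5,5-tetramethyl-1,3,2-dioxaborolan-2-yl)methyl]oxolan-3-ol | COc1ccc(C[C@@]2(O)CO[C@H](c3cc(OC)c(OCc4ccccc4)c(Br)c3)[C@H]2CB2OC(C)(C)C(C)(C)O2)cc1OCc1ccccc1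
F4 | step 8 | (3S,4R,5S)-3-[[3-(benzyloxy)-4-methoxyphenyl]methyl]-5-[4-(benzyloxy)-3-bromo-5-methoxyphenyl]-4-(hydroxymethyl)oxolan-3-ol | COc1ccc(C[C@@]2(O)CO[C@H](c3cc(OC)c(OCc4ccccc4)c(Br)c3)[C@H]2CO)cc1OCc1ccccc1
F5 | step 8 | penta-O-benzyl ether of 19 with the oxolane tertiary hydroxyl free | COc1ccc(C[C@@]2(O)CO[C@H](c3cc(OC)c(OCc4ccccc4)c(-c4cc([C@H]5c6cc(OCc7ccccc7)c(OC)cc6C[C@@](OCc6ccccc6)(CO)[C@@H]5CO)cc(OC)c4OCc4ccccc4)c3)[C@H]2CO)cc1OCc1ccccc1
F6 | step 9 | 1-[4-(benzyloxy)-3-methoxyphenyl]-3-bromopropan-2-one | COc1cc(CC(=O)CBr)ccc1OCc1ccccc1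
F7 | step 9 | 1-[4-(benzyloxy)-3-methoxyphenyl]-3-[[(1S,2E)-1-[4-(benzyloxy)-3-bromo-5-methoxyphenyl]-3-(4,4,5,5-tetramethyl-1,3,2-dioxaborolan-2-yl)prop-2-en-1-yl]oxy]propan-2-one | COc1cc(CC(=O)CO[C@H](c2cc(OC)c(OCc3ccccc3)c(Br)c2)/C=C/B2OC(C)(C)C(C)(C)O2)ccc1OCc1ccccc1
F8 | step 9 | (3S,4R,5S)-3-[[4-(benzyloxy)-3-methoxyphenyl]methyl]-5-[4-(benzyloxy)-3-bromo-5-methoxyphenyl]-4-[(4,4,5,5-tetramethyl-1,3,2-dioxaborolan-2-yl)methyl]oxolan-3-ol | COc1cc(C[C@@]2(O)CO[C@H](c3cc(OC)c(OCc4ccccc4)c(Br)c3)[C@H]2CB2OC(C)(C)C(C)(C)O2)ccc1OCc1ccccc1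
F9 | step 9 | (3S,4R,5S)-3-[[4-(benzyloxy)-3-methoxyphenyl]methyl]-5-[4-(benzyloxy)-3-bromo-5-methoxyphenyl]-4-(hydroxymethyl)oxolan-3-ol | COc1cc(C[C@@]2(O)CO[C@H](c3cc(OC)c(OCc4ccccc4)c(Br)c3)[C@H]2CO)ccc1OCc1ccccc1
F10 | step 9 | (1S,2S,3S)-7-(benzyloxy)-1-[4-(benzyloxy)-3-bromo-5-methoxyphenyl]-2,3-bis(hydroxymethyl)-6-methoxy-1,2,3,4-tetrahydronaphthalen-3-ol | COc1cc(cc(Br)c1OCc1ccccc1)[C@H]1c2cc(OCc3ccccc3)c(OC)cc2C[C@@](O)(CO)[C@@H]1CO
F11 | step 9 | pinacol arylboronate of F10 (Bpin in place of Br) | COc1cc(cc(B2OC(C)(C)C(C)(C)O2)c1OCc1ccccc1)[C@H]1c2cc(OCc3ccccc3)c(OC)cc2C[C@@](O)(CO)[C@@H]1CO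
F12 | step 9 | penta-O-benzyl ether of 19 with the tetralin tertiary hydroxyl free | COc1ccc(C[C@@]2(OCc3ccccc3)CO[C@H](c3cc(OC)c(OCc4ccccc4)c(-c4cc([C@H]5c6cc(OCc7ccccc7)c(OC)cc6C[C@@](O)(CO)[C@@H]5CO)cc(OC)c4OCc4ccccc4)c3)[C@H]2CO)cc1OCc1ccccc1
F0 | step 12 | none | none
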